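(Readings and results are simulated for an exercise; noise was put on by code.)

The amounts in the three earlier runs did not add up: D and L together fell short of the charge by a similar molarity at each charge.

common to all: G 37 mM (held)
- violet: L 0.26 M; run made earlier
- blue: L 0.36 M; run made earlier
- grey: L 0.81 M; run made earlier
- oak: L 0.80 M; time 10 h
- cedar: L 0.20 M; time 2.5 h

| run | time / min | D / % | L / % |
|---|---|---|---|
| violet | 6.00 | 0 | 73 |
| violet | 20.0 | 8 | 64 |
| violet | 40.0 | 15 | 52 |
| violet | 50.0 | 22 | 49 |
| violet | 80.0 | 30 | 37 |
| blue | 15.0 | 3 | 78 |
| blue | 30.0 | 8 | 69 |
| blue | 50.0 | 13 | 65 |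
| blue | 60.0 | 21 | 61 |
| blue | 80.0 | 21 | 58 |
| grey | 6.00 | 2 | 90 |
| grey | 20.0 | 4 | 90 |
| grey | 40.0 | 6 | 87 |
| grey | 50.0 | 7 | 84 |
| grey | 80.0 | 10 | 78 |

(scatter of a reading: 1.5 percentage points)

- given per volume of solution although it is solid: L
- at the start none of G is in solution
- at the start none of L is in solution
- what has only dissolved of L counts as not reacted

- which of the two ends with the higher amount of D, in percent of the L charged ("neither" if they lie within 2 percentage points) (oak / cedar / neither)
- D at the end, in percent of the L charged, oak
- D at the end, in percent of the L charged, cedar

At the last readings that gap averaged 0.0862 M. I read it as dissolved L, a saturated pool. The pool times the saturation concentration of G came to 0.00319 M^2. I call this the saturation product. As read, it is the value that dissolved L times dissolved G tend to while solid stands and G is held. If the step to D runs back, then while solid stands and G is held, D stops at a constant times this product: a ceiling in molarity, which is thermodynamic control.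

Oak looks nearly like the grey run, with 0.80 M of L against 0.81 M and the same G. But oak runs 10 h and grey was followed for 80.0 min. Grey made D at 0.0608 M/h and showed no clear bend, but the readings gave no value for the constant. So I committed to the straight line. It gave 76.0% of the charge in oak. It gave 75.9% in cedar, whose 0.152 M of D is less than its charge.

The forecast said neither, with 74% for oak and 73% for cedar: “The two are nearly equal.”

The flask gave cedar, with 27.7% in oak and 66.0% in cedar.

    G ⇌ J, rate k1*(csat - [J]) (kL = 0.00190 /s)
    X + J ⇌ D (K = 75.0 /M, k = 0.0130 /M/s)
    L ⇌ X, rate k3*(cs3 - [X]) while solid is left; crystals form when [X] > cs3 (solubility = 0.0820 M, k = 0.00510 /s)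

With the constant of the D step, the saturation product as read gives a ceiling of 0.239 M, which is 29.9% of oak's charge. Oak reached 27.7% and still held 62.0% as L at 10.0 h. Cedar's charge of 0.20 M was smaller than that ceiling, its L stood at 0% at 2.50 h, and in percent of its own charge it ended higher than oak. The falling back of D to X and J is the main reason for oak's low end: the oak run without it gave 99.0% instead of 27.7%.

In the neighbour flask, like oak but with 2.0 M of L, the ceiling gives 11.9% of the charge. The computed result there is 11.1%.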